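**Retrosynthetic overview**

- Feature (cyclopenta[c]pyridine numbering: N2, dienyl at C3): the cyclopentanone ring C4a–C5–C6–C7–C7a is attached to the pyridine ring only through the fully substituted carbinol carbon C5 (to C4a) and the ketone carbon C7 (to C7a). C5–C6–C7 can therefore arrive as one chiral lactate-derived piece and the pyridine as a C4/C5 dianion equivalent.
- Last bond: C3–C1' by Suzuki coupling of the 3-chloro bicycle with the (1E,3E,5S)-dienyl pinacolboronate, made from (S)-2-methylbutan-1-ol in five steps.
- Key disconnection: C4a–C5 and C7–C7a, both formed in one flask from 5-bromo-2-chloropyridine (metalated first at C4, then at C5) and a dioxolanone α-keto ester. This closes the cyclopentanone, the only ring formed; the pyridine ring is bought.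
- The keto ester comes from (R)-lactic acid via its cis pivalaldehyde acetal and C-oxalylation of the enolate anti to tert-butyl, which fixes C6. C5 is set by chelate-controlled aryl addition.

Key step: step 3

Remark: the keto ester 5 is assumed to be handled in its anhydrous keto form, since its ketone is expected to hydrate reversibly; it would be dried azeotropically with toluene before step 3.

**Step 1**
Reactants: 1 (R)-lactic acid
Product: 2 (2R,5R)-2-tert-butyl-5-methyl-1,3-dioxolan-4-one (cis)
Conditions: t-BuCHO, TsOH·H2O (cat.), H2SO4 (cat.), pentane, reflux, Dean–Stark; recrystallisation from pentane at −78 °C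
Reagents that add atoms: pivalaldehyde, CC(C)(C)C=O
Why: Acid-catalysed acetalisation under equilibrating conditions (Seebach self-regeneration of stereocentres) should favour the cis-2,5-disubstituted dioxolanone, so the new acetal centre C2 (R) is set by the lactate centre through this thermodynamic preference and upgraded by low-temperature crystallisation.

**Step 2**
Reactants: 2 (2R,5R)-2-tert-butyl-5-methyl-1,3-dioxolan-4-one; 3 dimethyl oxalate
Product: 5 methyl 2-[(2R,4S)-2-tert-butyl-4-methyl-5-oxo-1,3-dioxolan-4-yl]-2-oxoacetate, via lithium (2R)-2-tert-butyl-5-methyl-1,3-dioxol-4-olate 4 (not isolated)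
Conditions: LiN(i-Pr)2 (LDA), THF, −78 °C; cannulated into (CO2Me)2 (3 equiv), THF, −78 °C; AcOH, −78 °C
Reagents that add atoms: none
Why: Crossed Claisen C-acylation of the Seebach lithium enolate by dimethyl oxalate, in which the electrophile enters anti to the tert-butyl group so that the quaternary centre (4S) forms with retention of the lactate configuration, while the tetrahedral oxalate adduct, kept at −78 °C until the acid quench, should protect the product ketone from a second addition and from retro-Claisen reversal.

**Step 3**
Reactants: 6 5-bromo-2-chloropyridine; 5 methyl 2-[(2R,4S)-2-tert-butyl-4-methyl-5-oxo-1,3-dioxolan-4-yl]-2-oxoacetate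
Product: 11 methyl (5R,6S)-3-chloro-5,6-dihydroxy-6-methyl-7-oxo-6,7-dihydro-5H-cyclopenta[c]pyridine-5-carboxylate, via 5-bromo-2-chloro-4-lithiopyridine 7 (not isolated), via (5-bromo-2-chloropyridin-4-yl)magnesium bromide 8 (not isolated), via bromomagnesium alkoxide adduct 9 (not isolated), via C7a-magnesiated alkoxide 10 (not isolated)
Conditions: 6 (1.1 equiv), LiN(i-Pr)2, THF, −78 °C; MgBr2·OEt2, −78 °C; 5 (1.0 equiv), −78 → −40 °C; i-PrMgCl·LiCl (1.1 equiv), −40 → 0 °C; aq NH4Cl
Reagents that add atoms: none
Why: LiN(i-Pr)2 removes H4 of 6, the position ortho to bromine, and MgBr2 turns the labile 4-lithio species 7 into arylmagnesium 8, which resists halogen dance and pyridyne formation and adds only to the ketone of 5 (far more electrophilic than the ester or lactone carbonyls), forming C4a–C5 in alkoxide 9. Bromine–magnesium exchange by i-PrMgCl·LiCl, helped by the neighbouring alkoxide, then gives 10, whose C7a carbanion attacks the dioxolanone carbonyl in a 5-exo-trig acyl substitution (attack on the methyl ester would need a four-membered ring), forming C7–C7a; the tetrahedral intermediate collapses and the hemiacetal alkoxide loses pivalaldehyde, leaving the C7 ketone and the free C6 hydroxyl. The closest known reaction types are the addition of ortho-metalated bromopyridines to α-keto esters and the Parham cyclisation of an aryl halide onto an ester or lactone carbonyl, here simply run one after the other in the same flask. C6 (S) comes unchanged from 5, while C5 (R) is set in the addition by a Cram chelate in which magnesium bridges the ketone oxygen and the dioxolanone ring oxygen on C6, so that the aryl group enters from the face carrying the C-methyl group and not from the face covered by the dioxolanone ring; rotation about C5–C6 for ring closure then places the C5 hydroxyl cis to the methyl group and trans to the C6 hydroxyl. The step needs this facial selectivity, which chelation by the ester carbonyl could erode, and it needs C4 regioselectivity in the metalation, which the ortho-directing bromine secures at −78 °C.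

**Step 4**
Reactants: 12 (S)-2-methylbutan-1-ol
Product: 13 (S)-2-methylbutanal
Conditions: TEMPO (cat.), KBr (cat.), NaOCl, NaHCO3, CH2Cl2/H2O, 0 °C; dried CH2Cl2 solution used directly
Reagents that add atoms: none
Why: Anelli oxidation (TEMPO-catalysed hypochlorite oxidation) of a primary alcohol stops at the aldehyde under buffered biphasic conditions at 0 °C and should leave the α-stereocentre unepimerised.

**Step 5**
Reactants: 13 (S)-2-methylbutanal
Product: 14 ethyl (2E,4S)-2,4-dimethylhex-2-enoate
Conditions: Ph3P=C(CH3)CO2Et, CH2Cl2, rt → 40 °C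
Reagents that add atoms: ethyl 2-(triphenyl-λ5-phosphanylidene)propanoate, CCOC(=O)C(C)=P(c1ccccc1)(c1ccccc1)c1ccccc1
Why: Wittig olefination with a stabilised α-methyl ylide should give the trisubstituted (E)-enoate selectively under neutral conditions that do not epimerise the adjacent stereocentre.

**Step 6**
Reactants: 14 ethyl (2E,4S)-2,4-dimethylhex-2-enoate
Product: 15 (2E,4S)-2,4-dimethylhex-2-en-1-ol
Conditions: i-Bu2AlH (2.2 equiv), CH2Cl2, −78 °C; aq potassium sodium tartrate
Reagents that add atoms: none
Why: 1,2-Reduction of the conjugated ester by i-Bu2AlH at low temperature gives the allylic alcohol without touching the alkene geometry or the stereocentre.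

**Step 7**
Reactants: 15 (2E,4S)-2,4-dimethylhex-2-en-1-ol
Product: 16 (2E,4S)-2,4-dimethylhex-2-enal
Conditions: MnO2, CH2Cl2, rt
Reagents that add atoms: none
Why: Allylic oxidation with activated MnO2 is selective for the allylic alcohol and stops at the enal with the E geometry retained.

**Step 8**
Reactants: 16 (2E,4S)-2,4-dimethylhex-2-enal
Product: 17 2-[(1E,3E,5S)-3,5-dimethylhepta-1,3-dien-1-yl]-4,4,5,5-tetramethyl-1,3,2-dioxaborolane
Conditions: Cl2CHBpin, CrCl2, LiI, THF, rt
Reagents that add atoms: 2-(dichloromethyl)-4,4,5,5-tetramethyl-1,3,2-dioxaborolane, ClC(Cl)B1OC(C)(C)C(C)(C)O1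
Why: Takai–Utimoto boryl olefination, in which the geminal dichromium species formed from Cl2CHBpin and CrCl2 adds 1,2 to the aldehyde and eliminates to give the (E)-alkenylboronate, creating the (1E) alkene of the diene.

**Step 9**
Reactants: 11 methyl (5R,6S)-3-chloro-5,6-dihydroxy-6-methyl-7-oxo-6,7-dihydro-5H-cyclopenta[c]pyridine-5-carboxylate; 17 2-[(1E,3E,5S)-3,5-dimethylhepta-1,3-dien-1-yl]-4,4,5,5-tetramethyl-1,3,2-dioxaborolane
Product: 18 methyl (5R,6S)-3-[(1E,3E,5S)-3,5-dimethylhepta-1,3-dien-1-yl]-5,6-dihydroxy-6-methyl-7-oxo-6,7-dihydro-5H-cyclopenta[c]pyridine-5-carboxylate (target)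
Conditions: Pd(OAc)2 (cat.), SPhos (cat.), K3PO4, THF/H2O, 40 °C
Reagents that add atoms: none
Why: Suzuki–Miyaura coupling, in which the C3 chloride is activated for oxidative addition by the adjacent ring nitrogen and the para C7 ketone, the dienyl group is transferred with retention of both alkene geometries, and mild phosphate base at 40 °C is chosen to spare the tertiary diol, ketone and methyl ester.

**Compound list**

1 | (R)-lactic acid | C[C@@H](O)C(=O)O | starting material
2 | (2R,5R)-2-tert-butyl-5-methyl-1,3-dioxolan-4-one (cis) | C[C@H]1O[C@@H](C(C)(C)C)OC1=O | intermediate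
3 | dimethyl oxalate | COC(=O)C(=O)OC | starting material
4 | lithium (2R)-2-tert-butyl-5-methyl-1,3-dioxol-4-olate (enolate of 2, not isolated) | CC1=C(O[Li])O[C@H](C(C)(C)C)O1 | intermediate
5 | methyl 2-[(2R,4S)-2-tert-butyl-4-methyl-5-oxo-1,3-dioxolan-4-yl]-2-oxoacetate (tert-butyl cis to methyl) | COC(=O)C(=O)[C@]1(C)O[C@@H](C(C)(C)C)OC1=O | intermediate
6 | 5-bromo-2-chloropyridine | Clc1ccc(Br)cn1 | starting material
7 | 5-bromo-2-chloro-4-lithiopyridine (not isolated) | [Li]c1cc(Cl)ncc1Br | intermediate
8 | (5-bromo-2-chloropyridin-4-yl)magnesium bromide (not isolated) | Br[Mg]c1cc(Cl)ncc1Br | intermediate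
9 | bromomagnesium alkoxide of methyl (2R)-2-(5-bromo-2-chloropyridin-4-yl)-2-[(2R,4S)-2-tert-butyl-4-methyl-5-oxo-1,3-dioxolan-4-yl]-2-hydroxyacetate (not isolated) | COC(=O)[C@@](O[Mg]Br)(c1cc(Cl)ncc1Br)[C@]1(C)O[C@@H](C(C)(C)C)OC1=O | intermediate
10 | bromomagnesium alkoxide of methyl (2R)-2-[2-chloro-5-(chloromagnesio)pyridin-4-yl]-2-[(2R,4S)-2-tert-butyl-4-methyl-5-oxo-1,3-dioxolan-4-yl]-2-hydroxyacetate (not isolated) | COC(=O)[C@@](O[Mg]Br)(c1cc(Cl)ncc1[Mg]Cl)[C@]1(C)O[C@@H](C(C)(C)C)OC1=O | intermediate
11 | methyl (5R,6S)-3-chloro-5,6-dihydroxy-6-methyl-7-oxo-6,7-dihydro-5H-cyclopenta[c]pyridine-5-carboxylate | Clc1cc2c(cn1)C(=O)[C@@](C)(O)[C@@]2(O)C(=O)OC | intermediate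
12 | (S)-2-methylbutan-1-ol | CC[C@H](C)CO | starting material
13 | (S)-2-methylbutanal | CC[C@H](C)C=O | intermediate
14 | ethyl (2E,4S)-2,4-dimethylhex-2-enoate | CC[C@H](C)/C=C(C)/C(=O)OCC | intermediate
15 | (2E,4S)-2,4-dimethylhex-2-en-1-ol | CC[C@H](C)/C=C(C)/CO | intermediate
16 | (2E,4S)-2,4-dimethylhex-2-enal | CC[C@H](C)/C=C(C)/C=O | intermediate
17 | 2-[(1E,3E,5S)-3,5-dimethylhepta-1,3-dien-1-yl]-4,4,5,5-tetramethyl-1,3,2-dioxaborolane | CC[C@H](C)/C=C(C)/C=C/B1OC(C)(C)C(C)(C)O1 | intermediate
18 | methyl (5R,6S)-3-[(1E,3E,5S)-3,5-dimethylhepta-1,3-dien-1-yl]-5,6-dihydroxy-6-methyl-7-oxo-6,7-dihydro-5H-cyclopenta[c]pyridine-5-carboxylate | CC[C@H](C)/C=C(C)/C=C/c1cc2c(cn1)C(=O)[C@@](C)(O)[C@@]2(O)C(=O)OC | target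

**Step count**

Total: 9 steps. Longest linear sequence: 6 steps (steps 4–9, from 12 to 18); the lactate branch reaches the target in 4 steps (1, 2, 3, 9).

**Steps most likely to fail**

1. Step 3. The aryl addition may run through a non-chelated or ester-chelated transition state and give poor facial selectivity at C5. The lithiated pyridine may also undergo halogen dance before transmetalation, or the magnesium aldolate may fragment by retro-aldol cleavage during the exchange. The fallback makes the C5–C6 bond by an aldol addition instead, so that C5 is set in a different, lithium-bridged transition state. It sets out from arylmagnesium 8 (generated from 6) and dimethyl oxalate 3. Inverse addition of 8 to excess 3 at −78 °C should give methyl 2-(5-bromo-2-chloropyridin-4-yl)-2-oxoacetate F1. The lithium enolate 4 (from 2) would then add to the ketone of F1 at −78 °C, anti to the tert-butyl group, to give methyl (2R)-2-(5-bromo-2-chloropyridin-4-yl)-2-[(2R,4S)-2-tert-butyl-4-methyl-5-oxo-1,3-dioxolan-4-yl]-2-hydroxyacetate F2; any C5 epimer would be removed by chromatography. Treating isolated F2 with i-PrMgCl·LiCl (2.2 equiv, −40 → 0 °C) would effect the Parham cyclisation with loss of pivalaldehyde, and the route is rejoined at 11.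

2. Step 2. The tetrahedral adduct may collapse before the quench, so that the enolate adds a second time to the liberated ketone or the acylation reverts by retro-Claisen cleavage. The fallback sets out from enolate 4 (from 2). Aldol addition to methyl glyoxylate at −78 °C, again anti to the tert-butyl group, should give methyl 2-[(2R,4S)-2-tert-butyl-4-methyl-5-oxo-1,3-dioxolan-4-yl]-2-hydroxyacetate F3 as a mixture of carbinol epimers, which does not matter. Oxidation with Dess–Martin periodinane in CH2Cl2 then returns to 5.

3. Step 9. The phosphate base may trigger retro-aldol opening and reclosure of the β-hydroxy ketone, with loss of configuration at C5, or hydrolysis of the methyl ester. The fallback is a base-free Stille coupling, setting out from enal 16 and chloride 11. Hodgson stannyl olefination of 16 (Bu3SnCHBr2, CrCl2, LiI, THF/DMF) should give tributyl[(1E,3E,5S)-3,5-dimethylhepta-1,3-dien-1-yl]stannane F4. Coupling of F4 with 11 (Pd(PPh3)4, CuI, DMF, 80 °C) then returns to the target 18.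

**Further compounds**

F1 | step 3 | methyl 2-(5-bromo-2-chloropyridin-4-yl)-2-oxoacetate | COC(=O)C(=O)c1cc(Cl)ncc1Br
F2 | step 3 | methyl (2R)-2-(5-bromo-2-chloropyridin-4-yl)-2-[(2R,4S)-2-tert-butyl-4-methyl-5-oxo-1,3-dioxolan-4-yl]-2-hydroxyacetate | COC(=O)[C@@](O)(c1cc(Cl)ncc1Br)[C@]1(C)O[C@@H](C(C)(C)C)OC1=O
F3 | step 2 | methyl 2-[(2R,4S)-2-tert-butyl-4-methyl-5-oxo-1,3-dioxolan-4-yl]-2-hydroxyacetate (carbinol epimers) | COC(=O)C(O)[C@]1(C)O[C@@H](C(C)(C)C)OC1=O
F4 | step 9 | tributyl[(1E,3E,5S)-3,5-dimethylhepta-1,3-dien-1-yl]stannane | CC[C@H](C)/C=C(C)/C=C/[Sn](CCCC)(CCCC)CCCC
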